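**Retrosynthetic overview**
- Target ⇒ (H2, Pd/C: alkene saturation and loss of both O-benzyl groups) ⇒ C4′=C5′ alkene ⇒ cross-metathesis of two terminal alkenes: an aryl C5 fragment (benzoic acid carrying the C2′ acetate) and a C10 fragment, (R)-dec-9-en-2-yl acetate.
- Aryl fragment ⇒ CO2H from CHO (Pinnick) ⇒ CHO by Vilsmeier–Haack on the 5-alkylresorcinol dibenzyl ether ⇒ aryl–C1′ bond from ArMgBr + (R)-2-allyloxirane (C2′ from the chiral pool), alkoxide trapped as the acetate.
- ArBr ⇒ 3-bromophenol by meta C–H borylation/oxidation, then benzylation; (R)-2-allyloxirane ⇒ (R)-epichlorohydrin + vinylmagnesium bromide.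
- C10 fragment ⇒ (R)-propylene oxide + hept-6-enylmagnesium bromide (C12′ from the chiral pool), then acetylation.
- Rings: the benzene ring is bought (3-bromophenol) and no ring of the target is built; the only ring closed on the way is the oxirane of the C5 epoxide, opened again in the arylation.

Assumption: side-chain carbons are numbered C1′–C13′ from the ring, both acetoxy carbons (C2′, C12′) are R as read from the SMILES, and (R)-epichlorohydrin, (R)-propylene oxide, vinylmagnesium bromide solution and 7-bromohept-1-ene are bought.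

**Route**

Step 1
Reactants: 1 3-bromophenol
Product: 2 (3-bromophenoxy)(tert-butyl)dimethylsilane
Conditions: TBSCl (1.1 equiv), imidazole (2 equiv), CH2Cl2, rt
Reagents that add atoms: tert-butyldimethylsilyl chloride, CC(C)(C)[Si](C)(C)Cl
Why: O-silylation of the phenol gives a bulky silyl ether that shields both ortho C–H bonds in the next step; no stereocentre is involved.

Step 2
Reactants: 2 (3-bromophenoxy)(tert-butyl)dimethylsilane
Product: 4 3-bromo-5-[(tert-butyldimethylsilyl)oxy]phenol, via aryl pinacol boronate 3 (not isolated)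
Conditions: [Ir(OMe)(cod)]2 (1 mol %), 4,4′-di-tert-butyl-2,2′-bipyridine (2 mol %), HBpin (1.5 equiv), THF, 60 °C; then KHSO5 (as 2KHSO5·KHSO4·K2SO4), acetone/H2O, rt, 15 min
Reagents that add atoms: potassium peroxymonosulfate, [K+].[O-]S(=O)(=O)OO
Why: Sterically governed iridium-catalysed aromatic C–H borylation (Maleczka–Smith borylation/oxidation) reaches only C5, the one C–H with no ortho substituent, and KHSO5 oxidises the C–B bond to the phenol while C–Br and the silyl ether survive.

Step 3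
Reactants: 4 3-bromo-5-[(tert-butyldimethylsilyl)oxy]phenol
Product: 5 1,3-bis(benzyloxy)-5-bromobenzene
Conditions: BnBr (2.4 equiv), K2CO3 (1.5 equiv), CsF (1.5 equiv), DMF, rt → 60 °C
Reagents that add atoms: benzyl bromide, BrCc1ccccc1
Why: Williamson ether synthesis in which carbonate alkylates the free phenol and fluoride cleaves the aryl silyl ether to a phenoxide that is benzylated in the same flask.

Step 4
Reactants: 6 (R)-epichlorohydrin [(2R)-2-(chloromethyl)oxirane]; 7 vinylmagnesium bromide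
Product: 8 (2R)-1-chloropent-4-en-2-ol
Conditions: CuI (10 mol %), THF, −40 °C; aq. NH4Cl
Reagents that add atoms: none
Why: Copper-catalysed Grignard opening of the terminal epoxide at its CH2 carbon (SN2) is faster than attack on C–Cl; the stereocentre comes from the chiral pool, no bond to it is broken, and it stays R.

Step 5
Reactants: 8 (2R)-1-chloropent-4-en-2-ol
Product: 9 (2R)-2-(prop-2-en-1-yl)oxirane
Conditions: NaOH (powder), Et2O, rt; distil
Reagents that add atoms: none
Why: Intramolecular Williamson reaction (chlorohydrin to epoxide) displaces the primary chloride; the C–O bond at the stereocentre is untouched, so R is retained.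

Step 6
Reactants: 5 1,3-bis(benzyloxy)-5-bromobenzene; 9 (2R)-2-(prop-2-en-1-yl)oxirane
Product: 12 (2R)-1-[3,5-bis(benzyloxy)phenyl]pent-4-en-2-yl acetate, via aryl Grignard reagent 10 (not isolated), via bromomagnesium alkoxide 11 (not isolated)
Conditions: Mg, THF, 50 °C; CuI (10 mol %), 9 (1.2 equiv), −30 → 0 °C; then Ac2O (3 equiv), DMAP (10 mol %), 0 °C → rt
Reagents that add atoms: acetic anhydride, CC(=O)OC(C)=O
Why: Grignard formation, copper-catalysed SN2 opening of the epoxide at its terminal carbon and O-acylation of the alkoxide; the carbinol centre (C2′) is carried over from 9 and stays R because CH2Ar takes the CIP rank the oxirane CH2 held.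

Step 7
Reactants: 12 (2R)-1-[3,5-bis(benzyloxy)phenyl]pent-4-en-2-yl acetate
Product: 14 (2R)-1-[3,5-bis(benzyloxy)-2-formylphenyl]pent-4-en-2-yl acetate, via aryl iminium chloride 13 (not isolated)
Conditions: POCl3 (2 equiv), DMF, 0 → 40 °C; then H2O, 0 °C → rt
Reagents that add atoms: N,N-dimethylformamide, CN(C)C=O; water, O
Why: Vilsmeier–Haack formylation (electrophilic aromatic substitution) attacks the ring carbon next to the side chain, para to one benzyloxy group and ortho to the other, in preference to the more hindered carbon between the two ethers; water hydrolyses the iminium salt and the stereocentre is not involved.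

Step 8
Reactants: 14 (2R)-1-[3,5-bis(benzyloxy)-2-formylphenyl]pent-4-en-2-yl acetate
Product: 15 2-[(2R)-2-(acetyloxy)pent-4-en-1-yl]-4,6-bis(benzyloxy)benzoic acid
Conditions: NaClO2 (3 equiv), NaH2PO4 (3 equiv), 2-methylbut-2-ene (20 equiv), t-BuOH/THF/H2O, 0 °C → rt
Reagents that add atoms: sodium chlorite, [Na+].[O-]Cl=O
Why: Pinnick oxidation converts the hindered aryl aldehyde into the acid while excess 2-methylbut-2-ene traps HOCl before it can chlorinate the ring or the terminal alkene; acetate, benzyl ethers and the stereocentre are inert.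

Step 9
Reactants: 16 7-bromohept-1-ene; 17 (R)-propylene oxide [(2R)-2-methyloxirane]
Product: 19 (2R)-dec-9-en-2-ol, via hept-6-enyl Grignard reagent 18 (not isolated)
Conditions: Mg, THF, 40 °C; CuI (10 mol %), 17 (0.85 equiv), −30 → 0 °C; aq. NH4Cl
Reagents that add atoms: none
Why: Grignard formation and copper-catalysed SN2 opening of the epoxide at CH2; the carbinol centre (later C12′) comes from the chiral pool with retention (R).

Step 10
Reactants: 19 (2R)-dec-9-en-2-ol
Product: 20 (2R)-dec-9-en-2-yl acetate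
Conditions: Ac2O (1.5 equiv), pyridine, DMAP (5 mol %), CH2Cl2, rt
Reagents that add atoms: acetic anhydride, CC(=O)OC(C)=O
Why: DMAP-catalysed O-acylation of the secondary alcohol; no bond to the stereocentre is broken, so R is retained.

Step 11
Reactants: 15 2-[(2R)-2-(acetyloxy)pent-4-en-1-yl]-4,6-bis(benzyloxy)benzoic acid; 20 (2R)-dec-9-en-2-yl acetate
Product: 21 2-[(2R,12R)-2,12-bis(acetyloxy)tridec-4-en-1-yl]-4,6-bis(benzyloxy)benzoic acid (E/Z mixture)
Conditions: 20 (3 equiv), second-generation Hoveyda–Grubbs catalyst RuCl2(H2IMes)(=CH-C6H4-2-OiPr) (5 mol %), CH2Cl2, 40 °C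
Reagents that add atoms: none
Why: Olefin cross-metathesis of two unhindered terminal alkenes joins the fragments at C4′=C5′ with loss of ethene; excess 20 suppresses the homodimer of 15, the alkene geometry is irrelevant and both stereocentres are remote from the reacting carbons.

Step 12
Reactants: 21 2-[(2R,12R)-2,12-bis(acetyloxy)tridec-4-en-1-yl]-4,6-bis(benzyloxy)benzoic acid
Product: 22 2-[(2R,12R)-2,12-bis(acetyloxy)tridecyl]-4,6-dihydroxybenzoic acid
Conditions: H2 (1 atm), 10% Pd/C, EtOAc, rt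
Reagents that add atoms: none
Why: Heterogeneous catalytic hydrogenation saturates the alkene and hydrogenolyses both benzyl ethers at once; the secondary acetates (neither allylic after saturation nor benzylic), the acid and both stereocentres are untouched.

**Compound list**

1 | 3-bromophenol | Oc1cccc(Br)c1 | starting material
2 | (3-bromophenoxy)(tert-butyl)dimethylsilane | CC(C)(C)[Si](C)(C)Oc1cccc(Br)c1 | intermediate
3 | 2-{3-bromo-5-[(tert-butyldimethylsilyl)oxy]phenyl}-4,4,5,5-tetramethyl-1,3,2-dioxaborolane | CC(C)(C)[Si](C)(C)Oc1cc(Br)cc(c1)B1OC(C)(C)C(C)(C)O1 | intermediate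
4 | 3-bromo-5-[(tert-butyldimethylsilyl)oxy]phenol | CC(C)(C)[Si](C)(C)Oc1cc(O)cc(Br)c1 | intermediate
5 | 1,3-bis(benzyloxy)-5-bromobenzene | Brc1cc(OCc2ccccc2)cc(OCc2ccccc2)c1 | intermediate
6 | (R)-epichlorohydrin, (2R)-2-(chloromethyl)oxirane | ClC[C@H]1CO1 | starting material
7 | vinylmagnesium bromide | C=C[Mg]Br | starting material
8 | (2R)-1-chloropent-4-en-2-ol | ClC[C@H](O)CC=C | intermediate
9 | (2R)-2-(prop-2-en-1-yl)oxirane | C=CC[C@@H]1CO1 | intermediate
10 | [3,5-bis(benzyloxy)phenyl]magnesium bromide | Br[Mg]c1cc(OCc2ccccc2)cc(OCc2ccccc2)c1 | intermediate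
11 | bromomagnesium (2R)-1-[3,5-bis(benzyloxy)phenyl]pent-4-en-2-olate | C=CC[C@@H](O[Mg]Br)Cc1cc(OCc2ccccc2)cc(OCc2ccccc2)c1 | intermediate
12 | (2R)-1-[3,5-bis(benzyloxy)phenyl]pent-4-en-2-yl acetate | CC(=O)O[C@H](CC=C)Cc1cc(OCc2ccccc2)cc(OCc2ccccc2)c1 | intermediate
13 | N-({2-[(2R)-2-(acetyloxy)pent-4-en-1-yl]-4,6-bis(benzyloxy)phenyl}methylidene)-N-methylmethanaminium chloride | CC(=O)O[C@H](CC=C)Cc1cc(OCc2ccccc2)cc(OCc2ccccc2)c1C=[N+](C)C.[Cl-] | intermediate
14 | (2R)-1-[3,5-bis(benzyloxy)-2-formylphenyl]pent-4-en-2-yl acetate | CC(=O)O[C@H](CC=C)Cc1cc(OCc2ccccc2)cc(OCc2ccccc2)c1C=O | intermediate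
15 | 2-[(2R)-2-(acetyloxy)pent-4-en-1-yl]-4,6-bis(benzyloxy)benzoic acid | CC(=O)O[C@H](CC=C)Cc1cc(OCc2ccccc2)cc(OCc2ccccc2)c1C(=O)O | intermediate
16 | 7-bromohept-1-ene | C=CCCCCCBr | starting material
17 | (R)-propylene oxide, (2R)-2-methyloxirane | C[C@@H]1CO1 | starting material
18 | hept-6-en-1-ylmagnesium bromide | C=CCCCCC[Mg]Br | intermediate
19 | (2R)-dec-9-en-2-ol | C[C@@H](O)CCCCCCC=C | intermediate
20 | (2R)-dec-9-en-2-yl acetate | C[C@@H](OC(C)=O)CCCCCCC=C | intermediate
21 | 2-[(2R,12R)-2,12-bis(acetyloxy)tridec-4-en-1-yl]-4,6-bis(benzyloxy)benzoic acid (E/Z mixture, E isomer drawn) | CC(=O)O[C@H](C/C=C/CCCCCC[C@@H](C)OC(C)=O)Cc1cc(OCc2ccccc2)cc(OCc2ccccc2)c1C(=O)O | intermediate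
22 | 2-[(2R,12R)-2,12-bis(acetyloxy)tridecyl]-4,6-dihydroxybenzoic acid | CC(=O)O[C@H](CCCCCCCCC[C@@H](C)OC(C)=O)Cc1cc(O)cc(O)c1C(=O)O | target

**Step count**

Total steps: 12.
Longest linear sequence: 8 steps (1 → 2 → 3 → 6 → 7 → 8 → 11 → 12). The epoxide branch (steps 4, 5) and the C10 branch (steps 9, 10) run in parallel.

**Steps most likely to fail, with fallbacks**

Risk at step 6 (aryl Grignard opening of the volatile epoxide with acetylation in the flask). Possible failures are poor Grignard formation, bromohydrin formation from the epoxide, or aryl ketone from leftover Grignard and Ac2O. The fallback replaces the chiral-pool epoxide by a reagent-controlled asymmetric allylation. It sets out from Grignard reagent 10, which is quenched with allyl bromide (THF, 0 °C) to give 1,3-bis(benzyloxy)-5-(prop-2-en-1-yl)benzene F1. Dihydroxylation (OsO4 cat., N-methylmorpholine N-oxide, acetone/H2O) gives racemic 3-[3,5-bis(benzyloxy)phenyl]propane-1,2-diol F2, and NaIO4 (THF/H2O) cleaves it to [3,5-bis(benzyloxy)phenyl]acetaldehyde F3. Brown allylation with (+)-B-allyldiisopinocampheylborane ((+)-Ipc2B(allyl), from (−)-α-pinene, attack on the re face; Et2O, −78 °C, then NaOH/H2O2) gives (2R)-1-[3,5-bis(benzyloxy)phenyl]pent-4-en-2-ol F4. Acetylation (Ac2O, pyridine, DMAP) comes back to the route at 12.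

Risk at step 7 (Vilsmeier–Haack on 12). Possible failures are formylation at the carbon between the two benzyloxy groups, or a sluggish reaction next to the branched side chain. The fallback installs the formyl group before the side chain, where the two regioisomers can be separated cheaply by crystallisation. It sets out from bromide 5: POCl3/DMF gives, through N-{[2,4-bis(benzyloxy)-6-bromophenyl]methylidene}-N-methylmethanaminium chloride F5 and water, 2,4-bis(benzyloxy)-6-bromobenzaldehyde F6. Ethylene glycol with TsOH (toluene, water removal) gives 2-[2,4-bis(benzyloxy)-6-bromophenyl]-1,3-dioxolane F7. Mg in THF gives [3,5-bis(benzyloxy)-2-(1,3-dioxolan-2-yl)phenyl]magnesium bromide F8, which opens epoxide 9 under CuI catalysis to bromomagnesium (2R)-1-[3,5-bis(benzyloxy)-2-(1,3-dioxolan-2-yl)phenyl]pent-4-en-2-olate F9. Ac2O in the flask gives (2R)-1-[3,5-bis(benzyloxy)-2-(1,3-dioxolan-2-yl)phenyl]pent-4-en-2-yl acetate F10. Pyridinium tosylate in wet acetone removes the acetal and comes back to the route at 14.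

Risk at step 11 (cross-metathesis of the free acid 15). Possible failures are stalling of the ruthenium catalyst on the chelating ortho-alkoxybenzoic acid, or an inseparable acid/homodimer mixture. The fallback moves the fragment union ahead of the arene carboxylation, so the metathesis runs on neutral partners and the later oxidation meets no alkene. It sets out from acetates 12 and 20: the same ruthenium catalyst gives (2R,12R)-1-[3,5-bis(benzyloxy)phenyl]tridec-4-ene-2,12-diyl diacetate F11. Diimide (from 2-nitrobenzenesulfonylhydrazide and Et3N, CH2Cl2, rt) reduces the alkene without touching the benzyl ethers and gives (2R,12R)-1-[3,5-bis(benzyloxy)phenyl]tridecane-2,12-diyl diacetate F12. POCl3/DMF gives, through N-({2-[(2R,12R)-2,12-bis(acetyloxy)tridecyl]-4,6-bis(benzyloxy)phenyl}methylidene)-N-methylmethanaminium chloride F13 and water, (2R,12R)-1-[3,5-bis(benzyloxy)-2-formylphenyl]tridecane-2,12-diyl diacetate F14. NaClO2/NaH2PO4/2-methylbut-2-ene gives 2-[(2R,12R)-2,12-bis(acetyloxy)tridecyl]-4,6-bis(benzyloxy)benzoic acid F15. H2 over Pd/C comes back to the route at 22.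

**Further compounds**

F1 | step 6 | 1,3-bis(benzyloxy)-5-(prop-2-en-1-yl)benzene | C=CCc1cc(OCc2ccccc2)cc(OCc2ccccc2)c1
F2 | step 6 | 3-[3,5-bis(benzyloxy)phenyl]propane-1,2-diol (racemic) | OCC(O)Cc1cc(OCc2ccccc2)cc(OCc2ccccc2)c1
F3 | step 6 | [3,5-bis(benzyloxy)phenyl]acetaldehyde | O=CCc1cc(OCc2ccccc2)cc(OCc2ccccc2)c1
F4 | step 6 | (2R)-1-[3,5-bis(benzyloxy)phenyl]pent-4-en-2-ol | C=CC[C@@H](O)Cc1cc(OCc2ccccc2)cc(OCc2ccccc2)c1
F5 | step 7 | N-{[2,4-bis(benzyloxy)-6-bromophenyl]methylidene}-N-methylmethanaminium chloride | C[N+](C)=Cc1c(Br)cc(OCc2ccccc2)cc1OCc1ccccc1.[Cl-]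
F6 | step 7 | 2,4-bis(benzyloxy)-6-bromobenzaldehyde | O=Cc1c(Br)cc(OCc2ccccc2)cc1OCc1ccccc1
F7 | step 7 | 2-[2,4-bis(benzyloxy)-6-bromophenyl]-1,3-dioxolane | Brc1cc(OCc2ccccc2)cc(OCc2ccccc2)c1C1OCCO1
F8 | step 7 | [3,5-bis(benzyloxy)-2-(1,3-dioxolan-2-yl)phenyl]magnesium bromide | Br[Mg]c1cc(OCc2ccccc2)cc(OCc2ccccc2)c1C1OCCO1
F9 | step 7 | bromomagnesium (2R)-1-[3,5-bis(benzyloxy)-2-(1,3-dioxolan-2-yl)phenyl]pent-4-en-2-olate | C=CC[C@@H](O[Mg]Br)Cc1cc(OCc2ccccc2)cc(OCc2ccccc2)c1C1OCCO1
F10 | step 7 | (2R)-1-[3,5-bis(benzyloxy)-2-(1,3-dioxolan-2-yl)phenyl]pent-4-en-2-yl acetate | CC(=O)O[C@H](CC=C)Cc1cc(OCc2ccccc2)cc(OCc2ccccc2)c1C1OCCO1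
F11 | step 11 | (2R,12R)-1-[3,5-bis(benzyloxy)phenyl]tridec-4-ene-2,12-diyl diacetate (E/Z mixture, E isomer drawn) | CC(=O)O[C@H](C/C=C/CCCCCC[C@@H](C)OC(C)=O)Cc1cc(OCc2ccccc2)cc(OCc2ccccc2)c1
F12 | step 11 | (2R,12R)-1-[3,5-bis(benzyloxy)phenyl]tridecane-2,12-diyl diacetate | CC(=O)O[C@H](CCCCCCCCC[C@@H](C)OC(C)=O)Cc1cc(OCc2ccccc2)cc(OCc2ccccc2)c1
F13 | step 11 | N-({2-[(2R,12R)-2,12-bis(acetyloxy)tridecyl]-4,6-bis(benzyloxy)phenyl}methylidene)-N-methylmethanaminium chloride | CC(=O)O[C@H](CCCCCCCCC[C@@H](C)OC(C)=O)Cc1cc(OCc2ccccc2)cc(OCc2ccccc2)c1C=[N+](C)C.[Cl-]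
F14 | step 11 | (2R,12R)-1-[3,5-bis(benzyloxy)-2-formylphenyl]tridecane-2,12-diyl diacetate | CC(=O)O[C@H](CCCCCCCCC[C@@H](C)OC(C)=O)Cc1cc(OCc2ccccc2)cc(OCc2ccccc2)c1C=O
F15 | step 11 | 2-[(2R,12R)-2,12-bis(acetyloxy)tridecyl]-4,6-bis(benzyloxy)benzoic acid | CC(=O)O[C@H](CCCCCCCCC[C@@H](C)OC(C)=O)Cc1cc(OCc2ccccc2)cc(OCc2ccccc2)c1C(=O)O
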